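**Retrosynthetic overview**
- The target is the (2S,3S)-trans-2,3-diaryl-2,3-dihydrobenzofuran; its five phenols are unmasked last from four methyl ethers (BBr3) and one aryl triflate (hydroxide).
- Key disconnection: O1–C7a and C3–C3a are cut together, giving 3-methoxy-5-(6-methoxybenzofuran-2-yl)benzyne and a (2R,3R)-trans-stilbene oxide; the aryne inserts into one epoxide C–O bond, and the dihydrofuran ring is the only ring made (last), all others are bought.
- Enabling feature: C7a (bearing O1) and C3a (bearing C3) are adjacent, and C3a is flanked by the oxygenated C4. This is the pattern of a 3-alkoxybenzyne, which takes a nucleophile at C7a and leaves the carbanion at C3a. O1–C2–C3 with an aryl group on each carbon is a stilbene oxide, and a para-triflate on ring A (the C2 aryl) decides which C–O bond opens.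
- Aryne precursor: commercial 3-methoxy-2-(trimethylsilyl)phenyl triflate, iridium C–H borylation at its only unhindered C–H, then Suzuki coupling with 2-bromo-6-methoxybenzofuran.
- Epoxide: pterostilbene, O-triflation, Shi epoxidation.

Key step: step 6

Assumption: compounds 1, 4 and 6 are taken as commercial, and the target is read as the (2S,3S)-trans isomer, which a retentive transfer of the benzylic carbon from oxygen to carbon delivers from the (2R,3R)-epoxide.

Step 1
Reactants: 1 pterostilbene, 4-[(E)-2-(3,5-dimethoxyphenyl)ethenyl]phenol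
Product: 2 4-[(E)-2-(3,5-dimethoxyphenyl)ethenyl]phenyl trifluoromethanesulfonate
Conditions: Tf2O, pyridine, CH2Cl2, 0 °C
Reagents that add atoms: trifluoromethanesulfonic anhydride, O=S(=O)(OS(=O)(=O)C(F)(F)F)C(F)(F)F
Why: O-sulfonylation (triflation) of the only free phenol; the triflate serves as protecting group of ring A, as the electron-withdrawing group that later directs the epoxide opening, and as a shield of the dihydrofuran against Lewis acid in step 7.

Step 2
Reactants: 2 4-[(E)-2-(3,5-dimethoxyphenyl)ethenyl]phenyl trifluoromethanesulfonate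
Product: 3 4-[(2R,3R)-3-(3,5-dimethoxyphenyl)oxiran-2-yl]phenyl trifluoromethanesulfonate
Conditions: D-fructose-derived ketone catalyst of the Shi epoxidation (30 mol%), Oxone (2KHSO5·KHSO4·K2SO4), K2CO3, Bu4NHSO4, MeCN/dimethoxymethane/aq. Na2B4O7 buffer, 0 °C
Reagents that add atoms: potassium peroxymonosulfate, [K+].[O-]S(=O)(=O)OO
Why: Shi asymmetric epoxidation, in which the dioxirane of the D-fructose-derived ketone transfers oxygen to the E-alkene through a spiro transition state and, as for E-stilbene itself, should give the (R,R)-epoxide with both stereocenters set by the catalyst; with no para-donor on either ring the epoxide should survive work-up.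

Step 3
Reactants: 4 3-methoxy-2-(trimethylsilyl)phenyl trifluoromethanesulfonate
Product: 5 3-methoxy-5-(4,4,5,5-tetramethyl-1,3,2-dioxaborolan-2-yl)-2-(trimethylsilyl)phenyl trifluoromethanesulfonate
Conditions: [Ir(OMe)(cod)]2 (1.5 mol%), 4,4'-di-tert-butyl-2,2'-bipyridine (3 mol%), B2pin2, cyclohexane, 60 °C
Reagents that add atoms: bis(pinacolato)diboron, CC1(C)OB(OC1(C)C)B1OC(C)(C)C(C)(C)O1
Why: iridium-catalysed C–H borylation is governed by sterics, and C5 is the only C–H without an ortho substituent (C4 lies next to OMe, C6 next to OTf), which is the carbon that must carry the benzofuran; the aryl triflate and the C–Si bond are inert to the iridium boryl catalyst.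

Step 4
Reactants: 6 6-methoxy-1-benzofuran
Product: 8 2-bromo-6-methoxy-1-benzofuran, via (6-methoxy-1-benzofuran-2-yl)lithium 7 (not isolated)
Conditions: n-BuLi, THF, −78 °C; then BrCCl2CCl2Br, −78 °C to rt
Reagents that add atoms: 1,2-dibromo-1,1,2,2-tetrachloroethane, BrC(Cl)(Cl)C(Cl)(Cl)Br
Why: lithiation–bromination, with deprotonation at C2 (the most acidic C–H of benzofuran) followed by halophilic attack of the 2-lithio species on the bromine donor; the product is used at once because 2-bromobenzofurans are labile.

Step 5
Reactants: 5 3-methoxy-5-(4,4,5,5-tetramethyl-1,3,2-dioxaborolan-2-yl)-2-(trimethylsilyl)phenyl trifluoromethanesulfonate, 8 2-bromo-6-methoxy-1-benzofuran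
Product: 9 3-methoxy-5-(6-methoxy-1-benzofuran-2-yl)-2-(trimethylsilyl)phenyl trifluoromethanesulfonate
Conditions: Pd(PPh3)4 (5 mol%), K3PO4, 1,4-dioxane/H2O, 50 °C
Reagents that add atoms: none
Why: Suzuki–Miyaura coupling, in which zerovalent palladium with triphenylphosphine should insert into the heteroaryl C–Br bond much faster than into the aryl triflate flanked by the trimethylsilyl group, and the fluoride-free phosphate base should leave the silyl triflate untouched.

Step 6
Reactants: 9 3-methoxy-5-(6-methoxy-1-benzofuran-2-yl)-2-(trimethylsilyl)phenyl trifluoromethanesulfonate, 3 4-[(2R,3R)-3-(3,5-dimethoxyphenyl)oxiran-2-yl]phenyl trifluoromethanesulfonate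
Product: 12 4-[(2S,3S)-3-(3,5-dimethoxyphenyl)-4-methoxy-6-(6-methoxy-1-benzofuran-2-yl)-2,3-dihydro-1-benzofuran-2-yl]phenyl trifluoromethanesulfonate, via aryne 10 (not isolated), via epoxonium aryl-anion zwitterion 11 (not isolated)
Conditions: CsF (3 equiv), MeCN, 25 °C; 9 added slowly to 3 (2 equiv)
Reagents that add atoms: none
Why: Proposed new method: fluoride removes the trimethylsilyl group of 9 and triflate leaves to give aryne 10, whose methoxy group (inductive effect and aryne distortion) steers the epoxide oxygen of 3 onto the future C7a and leaves the carbanion on the future C3a in zwitterion 11; the epoxonium then breaks its O–C bond at the carbon bearing the dimethoxyphenyl ring, and this carbon is caught from the front by the neighbouring aryl anion in an asynchronous, ion-pair-like collapse. The closest known reaction type is the fluoride-triggered insertion of arynes into the benzylic C–O bond of monoaryl oxiranes to give 2,3-dihydrobenzofurans, which has not been shown for a trans-1,2-diaryl oxirane or with transfer of chirality. The dihydrofuran ring closes as a formal [3+2] annulation; because the breaking C–O bond lies inside the forming five-membered ring (5-endo-tet, not feasible as a concerted backside displacement), closure should run by front-side recombination with benzylic-cation character. C2 keeps the spatial arrangement of the epoxide because its C–O bond is never broken (the descriptor changes from R to S only through the change in priorities), and C3 is controlled by the C2 aryl group, the new C–C bond forming on the face vacated by oxygen, which is also the face that places the two aryl groups trans. The step needs two regioselectivities: that of the aryne, secured by the oxygen at C4, and that of the C–O cleavage, secured by the para-triflate of ring A, which destabilises positive charge at its own benzylic carbon far more than the two meta-methoxy groups do at the other.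

Step 7
Reactants: 12 4-[(2S,3S)-3-(3,5-dimethoxyphenyl)-4-methoxy-6-(6-methoxy-1-benzofuran-2-yl)-2,3-dihydro-1-benzofuran-2-yl]phenyl trifluoromethanesulfonate
Product: 13 4-[(2S,3S)-3-(3,5-dihydroxyphenyl)-4-hydroxy-6-(6-hydroxy-1-benzofuran-2-yl)-2,3-dihydro-1-benzofuran-2-yl]phenyl trifluoromethanesulfonate
Conditions: BBr3 (10 equiv), CH2Cl2, −78 to 0 °C; then H2O
Reagents that add atoms: none
Why: Lewis-acid cleavage of the four aryl methyl ethers (BBr3 demethylation), in which the electron-poor para-triflyloxyphenyl group at C2 disfavours ionisation of the benzylic C2–O bond, so that ring opening and loss of the C2 configuration should be suppressed while C3 is not touched.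

Step 8
Reactants: 13 4-[(2S,3S)-3-(3,5-dihydroxyphenyl)-4-hydroxy-6-(6-hydroxy-1-benzofuran-2-yl)-2,3-dihydro-1-benzofuran-2-yl]phenyl trifluoromethanesulfonate
Product: 14 5-[(2S,3S)-4-hydroxy-6-(6-hydroxy-1-benzofuran-2-yl)-2-(4-hydroxyphenyl)-2,3-dihydro-1-benzofuran-3-yl]benzene-1,3-diol
Conditions: Et4NOH (aq., excess), 1,4-dioxane, 25 °C, argon; then aq. HCl to pH 5
Reagents that add atoms: none
Why: sulfonate ester hydrolysis, in which hydroxide attacks the sulfur of the aryl triflate (S–O cleavage) and releases the fifth phenol at room temperature; no bond at C2 or C3 is involved, so the (2S,3S) configuration should be kept.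

**Compound list**
1 | pterostilbene, 4-[(E)-2-(3,5-dimethoxyphenyl)ethenyl]phenol | COc1cc(/C=C/c2ccc(O)cc2)cc(OC)c1 | starting material
2 | 4-[(E)-2-(3,5-dimethoxyphenyl)ethenyl]phenyl trifluoromethanesulfonate | COc1cc(/C=C/c2ccc(OS(=O)(=O)C(F)(F)F)cc2)cc(OC)c1 | intermediate
3 | 4-[(2R,3R)-3-(3,5-dimethoxyphenyl)oxiran-2-yl]phenyl trifluoromethanesulfonate | FC(F)(F)S(=O)(=O)Oc1ccc(cc1)[C@H]2O[C@@H]2c3cc(OC)cc(OC)c3 | intermediate
4 | 3-methoxy-2-(trimethylsilyl)phenyl trifluoromethanesulfonate | COc1cccc(OS(=O)(=O)C(F)(F)F)c1[Si](C)(C)C | starting material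
5 | 3-methoxy-5-(4,4,5,5-tetramethyl-1,3,2-dioxaborolan-2-yl)-2-(trimethylsilyl)phenyl trifluoromethanesulfonate | COc1cc(cc(OS(=O)(=O)C(F)(F)F)c1[Si](C)(C)C)B1OC(C)(C)C(C)(C)O1 | intermediate
6 | 6-methoxy-1-benzofuran | COc1ccc2ccoc2c1 | starting material
7 | (6-methoxy-1-benzofuran-2-yl)lithium (not isolated) | [Li]c1cc2ccc(OC)cc2o1 | intermediate
8 | 2-bromo-6-methoxy-1-benzofuran | Brc1cc2ccc(OC)cc2o1 | intermediate
9 | 3-methoxy-5-(6-methoxy-1-benzofuran-2-yl)-2-(trimethylsilyl)phenyl trifluoromethanesulfonate | COc1cc(cc(OS(=O)(=O)C(F)(F)F)c1[Si](C)(C)C)-c1cc2ccc(OC)cc2o1 | intermediate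
10 | aryne, 3-methoxy-5-(6-methoxy-1-benzofuran-2-yl)benzyne (not isolated) | COC1=CC(=CC#C1)c1cc2ccc(OC)cc2o1 | intermediate
11 | epoxonium aryl-anion zwitterion: oxygen of 3 bonded to the aryne carbon meta to OMe, carbanion on the carbon between O+ and OMe (not isolated) | FC(F)(F)S(=O)(=O)Oc1ccc(cc1)[C@H]2[O+](c3cc(cc(OC)[c-]3)-c3cc4ccc(OC)cc4o3)[C@@H]2c5cc(OC)cc(OC)c5 | intermediate
12 | 4-[(2S,3S)-3-(3,5-dimethoxyphenyl)-4-methoxy-6-(6-methoxy-1-benzofuran-2-yl)-2,3-dihydro-1-benzofuran-2-yl]phenyl trifluoromethanesulfonate | FC(F)(F)S(=O)(=O)Oc1ccc([C@H]2Oc3cc(-c4cc5ccc(OC)cc5o4)cc(OC)c3[C@@H]2c2cc(OC)cc(OC)c2)cc1 | intermediate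
13 | 4-[(2S,3S)-3-(3,5-dihydroxyphenyl)-4-hydroxy-6-(6-hydroxy-1-benzofuran-2-yl)-2,3-dihydro-1-benzofuran-2-yl]phenyl trifluoromethanesulfonate | FC(F)(F)S(=O)(=O)Oc1ccc([C@H]2Oc3cc(-c4cc5ccc(O)cc5o4)cc(O)c3[C@@H]2c2cc(O)cc(O)c2)cc1 | intermediate
14 | 5-[(2S,3S)-4-hydroxy-6-(6-hydroxy-1-benzofuran-2-yl)-2-(4-hydroxyphenyl)-2,3-dihydro-1-benzofuran-3-yl]benzene-1,3-diol | Oc1ccc([C@H]2Oc3cc(-c4cc5ccc(O)cc5o4)cc(O)c3[C@@H]2c2cc(O)cc(O)c2)cc1 | target

Total step count: 8. Longest linear sequence: 5 steps (for example steps 3, 5, 6, 7, 8).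

**Steps most likely to fail**

Step 6. The epoxide oxygen may be too weak a nucleophile, so that the aryne is consumed by fluoride, by acetonitrile or by the benzofuran of another molecule. The wrong C–O bond may open, or the zwitterion may decay by proton transfer to an enol ether or close to the cis isomer. The fallback makes the two bonds one after the other by known reactions, with inversion at both carbons; it sets out from 2 and 8 and comes back at 12.
- Stilbene 2 would be epoxidised with the enantiomeric ketone catalyst (from L-sorbose) and KHSO5 to 4-[(2S,3S)-3-(3,5-dimethoxyphenyl)oxiran-2-yl]phenyl trifluoromethanesulfonate F1.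
- Bromide 8 would be coupled with commercial (3,5-dimethoxyphenyl)boronic acid (COc1cc(cc(OC)c1)B(O)O; Pd(PPh3)4, K2CO3, dioxane/H2O) to 2-(3,5-dimethoxyphenyl)-6-methoxy-1-benzofuran F2.
- n-BuLi in THF at 0 °C should lithiate F2 between the two methoxy groups to [2,6-dimethoxy-4-(6-methoxy-1-benzofuran-2-yl)phenyl]lithium F3.
- F3 with BF3·OEt2 at −78 °C should open F1 with inversion at the benzylic carbon that carries the dimethoxyphenyl ring (the same electronic bias as in the main route), giving, after NH4Cl work-up, 4-[(1R,2S)-2-(3,5-dimethoxyphenyl)-2-[2,6-dimethoxy-4-(6-methoxy-1-benzofuran-2-yl)phenyl]-1-hydroxyethyl]phenyl trifluoromethanesulfonate F4.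
- Mesylation (MsCl, Et3N, CH2Cl2, 0 °C) would give 4-[(1R,2S)-2-(3,5-dimethoxyphenyl)-2-[2,6-dimethoxy-4-(6-methoxy-1-benzofuran-2-yl)phenyl]-1-(methanesulfonyloxy)ethyl]phenyl trifluoromethanesulfonate F5.
- Warming F5 in MeCN should let one of the two equivalent flanking methoxy oxygens displace the mesylate with inversion (5-exo-tet); the methyloxonium ion then loses its methyl group to the mesylate anion and 12 results.
- The double inversion should turn the (2S,3S)-epoxide into the same (2S,3S)-trans product.

Step 7. The Lewis acid may open the dihydrofuran at C2–O with loss of configuration, and HBr may attack the electron-rich phenols or the benzofuran. The fallback abandons Lewis acids for SN2 dealkylation by a soft nucleophile, sets out from 12 and comes back at 14, merging steps 7 and 8; no new compound is made (F0). Excess sodium ethanethiolate in DMF at about 120 °C should remove the four methyl groups and, by attack at sulfur, the triflate in the same operation. Thiolate is too weak a base to deprotonate C3, and the secondary benzylic ether carbon C2 is a far poorer SN2 site than methyl.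

Step 5. The basic aqueous medium may strip the trimethylsilyl group or release the aryne early, zerovalent palladium may insert into the aryl triflate, and the labile 2-bromobenzofuran may decompose before it couples. The fallback reverses the polarity of the coupling and runs it without base; it sets out from 5 and 7 and comes back at 9, without making 8.
- CuBr2 in MeOH/H2O should convert boronate 5 into 5-bromo-3-methoxy-2-(trimethylsilyl)phenyl trifluoromethanesulfonate F6.
- Lithio compound 7 (made from 6 as in step 4) with ZnCl2 in THF should give (6-methoxy-1-benzofuran-2-yl)zinc chloride F7.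
- Negishi coupling of F6 with F7 (Pd(PPh3)4, THF, 25 °C) under neutral, anhydrous conditions should give 9.

**Further compounds**
F1 | step 6 | 4-[(2S,3S)-3-(3,5-dimethoxyphenyl)oxiran-2-yl]phenyl trifluoromethanesulfonate | FC(F)(F)S(=O)(=O)Oc1ccc(cc1)[C@@H]2O[C@H]2c3cc(OC)cc(OC)c3
F2 | step 6 | 2-(3,5-dimethoxyphenyl)-6-methoxy-1-benzofuran | COc1ccc2cc(oc2c1)-c1cc(OC)cc(OC)c1
F3 | step 6 | [2,6-dimethoxy-4-(6-methoxy-1-benzofuran-2-yl)phenyl]lithium | [Li]c1c(OC)cc(cc1OC)-c1cc2ccc(OC)cc2o1
F4 | step 6 | 4-[(1R,2S)-2-(3,5-dimethoxyphenyl)-2-[2,6-dimethoxy-4-(6-methoxy-1-benzofuran-2-yl)phenyl]-1-hydroxyethyl]phenyl trifluoromethanesulfonate | FC(F)(F)S(=O)(=O)Oc1ccc(cc1)[C@H](O)[C@@H](c1cc(OC)cc(OC)c1)c1c(OC)cc(cc1OC)-c1cc2ccc(OC)cc2o1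
F5 | step 6 | 4-[(1R,2S)-2-(3,5-dimethoxyphenyl)-2-[2,6-dimethoxy-4-(6-methoxy-1-benzofuran-2-yl)phenyl]-1-(methanesulfonyloxy)ethyl]phenyl trifluoromethanesulfonate | FC(F)(F)S(=O)(=O)Oc1ccc(cc1)[C@H](OS(C)(=O)=O)[C@@H](c1cc(OC)cc(OC)c1)c1c(OC)cc(cc1OC)-c1cc2ccc(OC)cc2o1
F0 | step 7 | none | none
F6 | step 5 | 5-bromo-3-methoxy-2-(trimethylsilyl)phenyl trifluoromethanesulfonate | COc1cc(Br)cc(OS(=O)(=O)C(F)(F)F)c1[Si](C)(C)C
F7 | step 5 | (6-methoxy-1-benzofuran-2-yl)zinc chloride | COc1ccc2cc([Zn]Cl)oc2c1
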